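**Plan**

1. Numbering used throughout: five-membered ring C1(CH3)–C2–C3–C4(OH)(i-Pr)–C5(H); seven-membered ring C5–C6(O-angeloyl)–C7–C8(CH3)–C9–C10(OH)–C1, epoxide on C8–C9. β is the face of the C1 methyl, α the other; bicyclo[5.3.0]decane names below use these locants.
2. Enabling feature: in the seven-membered ring the lone methylene C7 is flanked by two functionalised pairs (C5/C6 and C8/C9), and the quaternary C1 sits next to the C10 carbinol. This is a masked cyclohepta-1,4-diene, the product of a [3,3] shift of a cyclopropane C6–C7–C8 that carries a methylcyclopentenyl arm (C5=C1) on C6 and an E-siloxyvinyl arm (C9=C10) on C8.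
3. Retrosynthetic cuts, in order: C6–O acyl; C4–isopropyl; C5–H/C6–O (hydroboration of C5=C6); epoxide oxygen (from C8=C9); C1–C10 with C6–C8 re-formed (Cope retron); C9=C10 (one-carbon homologation); the cyclopropane methylene C7; C5–C6 (Suzuki).
4. Forward: the five-membered ring is 3-methylcyclopent-2-enone (C4 masked as a ketal); C5–C6 joins it to the Z-iodide from propargyl alcohol; cyclopropanation and arm extension follow; the Cope shift closes the seven-membered ring; oxygenation, isopropyl addition and acylation finish.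
5. Stereochemistry: the dioxaborolane-controlled cyclopropanation sets C6/C8 (the only reagent control). The boat transition state passes this to C1, the E enol ether fixes C10, O10 directs the epoxide (C8, C9), and the C1 methyl steers the isopropyl addition (C4) and the hydroboration (C5, C6).

Key step: step 10

Remark: C4 travels as its ethylene ketal from step 2 to step 11, because a free cyclopentenone would compete with the aldehyde for the ylide and for the silyl triflate; the key step is therefore run on the ketal of the enone, and the dienone appears one step later.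

Assumption: the (4R,5R)-dioxaborolane is taken to deliver methylene to the same face of the C=C–CH2OH unit as it does with simple allylic alcohols, whatever the substitution; if the other enantiomer formed, the (4S,5S) reagent would be used.

**Route**

Step 1
Reactants: 1 3-methylcyclopent-2-en-1-one
Product: 3 2-bromo-3-methylcyclopent-2-en-1-one, via dibromo ketone 2 (not isolated)
Conditions: Br2, CH2Cl2, 0 °C; then Et3N, 0 °C → rt
Reagents that add atoms: bromine, BrBr
Why: Bromine adds across the enone alkene and triethylamine removes HBr from the α,β-dibromo ketone, the standard bromination–dehydrobromination route to 2-bromo enones.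

Step 2
Reactants: 3 2-bromo-3-methylcyclopent-2-en-1-one
Product: 4 6-bromo-7-methyl-1,4-dioxaspiro[4.4]non-6-ene
Conditions: HOCH2CH2OH, p-TsOH·H2O (cat.), benzene, reflux, Dean–Stark
Reagents that add atoms: ethylene glycol, OCCO
Why: Acid-catalysed ketalisation with azeotropic removal of water, in which the vinyl bromide keeps the alkene at C1=C5; the ketal permits bromine–lithium exchange and shields C4 from the ylide, the mercury salt and the silyl triflate used later.

Step 3
Reactants: 5 prop-2-yn-1-ol
Product: 7 (Z)-3-iodo-2-methylprop-2-en-1-ol, via alkenylmagnesium alkoxide 6 (not isolated)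
Conditions: MeMgBr (2.5 equiv), CuI (10 mol%), Et2O, −10 °C → rt; then I2, −10 °C
Reagents that add atoms: methylmagnesium bromide, C[Mg]Br; iodine, II
Why: Copper-catalysed carbomagnesiation of the propargylic magnesium alkoxide places methyl on the internal carbon and magnesium on the terminal carbon in an anti sense within a five-membered chelate, so iodinolysis should give only the Z-iodide.

Step 4
Reactants: 4 6-bromo-7-methyl-1,4-dioxaspiro[4.4]non-6-ene; 7 (Z)-3-iodo-2-methylprop-2-en-1-ol
Product: 10 (Z)-2-methyl-3-(7-methyl-1,4-dioxaspiro[4.4]non-6-en-6-yl)prop-2-en-1-ol, via alkenyllithium 8 (not isolated), via lithium alkenylborate 9 (not isolated)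
Conditions: n-BuLi, THF, −78 °C; B(Oi-Pr)3, −78 °C → rt; then 7, Pd(OAc)2 (5 mol%), SPhos (10 mol%), aq. K3PO4, 50 °C
Reagents that add atoms: none
Why: Bromine–lithium exchange, trapping as the triisopropyl borate and Suzuki–Miyaura coupling of this ate complex with the alkenyl iodide form C5–C6 with retention of both alkene geometries, a bulky biarylphosphine being used because the boron-bearing carbon is flanked on both sides.

Step 5
Reactants: 10 (Z)-2-methyl-3-(7-methyl-1,4-dioxaspiro[4.4]non-6-en-6-yl)prop-2-en-1-ol
Product: 11 [(1S,2R)-1-methyl-2-(7-methyl-1,4-dioxaspiro[4.4]non-6-en-6-yl)cyclopropyl]methanol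
Conditions: Zn(CH2I)2·DME (from Et2Zn, CH2I2, DME), (4R,5R)-2-butyl-N,N,N′,N′-tetramethyl-1,3,2-dioxaborolane-4,5-dicarboxamide (1.2 equiv), CH2Cl2, −10 °C → rt
Reagents that add atoms: diiodomethane, ICI
Why: In this dioxaborolane-controlled Simmons–Smith reaction (Charette cyclopropanation) the zinc alkoxide–boronate complex delivers the methylene C7 to one face of the allylic alkene only, giving the 6R,8S ring (route numbering) and turning the Z geometry of 10 into the cis relation of the two future vinyl arms, while the tetrasubstituted ring alkene has no alkoxide to guide the carbenoid.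

Step 6
Reactants: 11 [(1S,2R)-1-methyl-2-(7-methyl-1,4-dioxaspiro[4.4]non-6-en-6-yl)cyclopropyl]methanol
Product: 12 (1S,2R)-1-methyl-2-(7-methyl-1,4-dioxaspiro[4.4]non-6-en-6-yl)cyclopropane-1-carbaldehyde
Conditions: Dess–Martin periodinane, NaHCO3, CH2Cl2, 0 °C
Reagents that add atoms: none
Why: Buffered Dess–Martin oxidation of the neopentyl-type primary alcohol gives an aldehyde without α-hydrogen; the retro-Claisen shift open to a cis-2-vinylcyclopropanecarbaldehyde is held back by the same inward C1 methyl that slows step 10, and 12 is used at once.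

Step 7
Reactants: 12 (1S,2R)-1-methyl-2-(7-methyl-1,4-dioxaspiro[4.4]non-6-en-6-yl)cyclopropane-1-carbaldehyde; 13 (methoxymethyl)triphenylphosphonium chloride
Product: 15 6-[(1R,2S)-2-(2-methoxyethenyl)-2-methylcyclopropyl]-7-methyl-1,4-dioxaspiro[4.4]non-6-ene (E/Z mixture), via methoxymethylene ylide 14 (not isolated)
Conditions: 13, KN(SiMe3)2, THF, 0 °C; then 12, −78 °C → rt
Reagents that add atoms: none
Why: Wittig methoxymethylenation of the only carbonyl group present should give the enol ether as an E/Z mixture that converges in step 8 and is kept at or below room temperature because its E isomer is already a cis-divinylcyclopropane.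

Step 8
Reactants: 15 6-[(1R,2S)-2-(2-methoxyethenyl)-2-methylcyclopropyl]-7-methyl-1,4-dioxaspiro[4.4]non-6-ene
Product: 17 2-[(1R,2R)-1-methyl-2-(7-methyl-1,4-dioxaspiro[4.4]non-6-en-6-yl)cyclopropyl]acetaldehyde, via mercurio aldehyde 16 (not isolated)
Conditions: Hg(OAc)2, THF–H2O (10:1), 0 °C; then sat. aq. KI
Reagents that add atoms: water, O
Why: Oxymercuration of the enol ether in wet THF followed by iodide-induced demercuration frees the homologated aldehyde near neutrality, so the allylic ketal, which aqueous acid would remove, should stay in place.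

Step 9
Reactants: 17 2-[(1R,2R)-1-methyl-2-(7-methyl-1,4-dioxaspiro[4.4]non-6-en-6-yl)cyclopropyl]acetaldehyde
Product: 18 tert-butyl({(E)-2-[(1S,2R)-1-methyl-2-(7-methyl-1,4-dioxaspiro[4.4]non-6-en-6-yl)cyclopropyl]ethenyl}oxy)dimethylsilane
Conditions: TBSOTf, Et3N, CH2Cl2, −78 → 0 °C
Reagents that add atoms: tert-butyldimethylsilyl trifluoromethanesulfonate, CC(C)(C)[Si](C)(C)OS(=O)(=O)C(F)(F)F
Why: Soft enolisation with silyl triflate and amine converts the only enolisable carbonyl into its silyl enol ether, and the quaternary cyclopropane carbon C8 on C9 disfavours a cis relation to the siloxy group, so the E isomer should predominate and any Z isomer stays inert in step 10.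

Step 10
Reactants: 18 tert-butyl({(E)-2-[(1S,2R)-1-methyl-2-(7-methyl-1,4-dioxaspiro[4.4]non-6-en-6-yl)cyclopropyl]ethenyl}oxy)dimethylsilane
Product: 19 (1S,10R)-10-(tert-butyldimethylsilyloxy)-4,4-(ethylenedioxy)-1,8-dimethylbicyclo[5.3.0]deca-5,8-diene
Conditions: PhMe (degassed, 0.02 M), Et3N (trace), 110 °C, sealed tube
Reagents that add atoms: none
Why: The E-siloxyvinyl arm on C8 and the cyclopentenyl arm on C6 are cis on the three-membered ring and fold over it into the boat transition state of a concerted, suprafacial [3,3]-sigmatropic shift (cis-divinylcyclopropane–cycloheptadiene Cope rearrangement, known for siloxyvinyl arms and for termini that become quaternary carbons), in which C1 bonds to C10 while C6–C8 breaks, driven by release of cyclopropane strain. The seven-membered ring C5–C6–C7–C8–C9–C10–C1 closes in the sigmatropic C1–C10 bond formation itself, as a ring expansion of the cyclopropane and not by cyclisation of an open chain, the five-membered ring being already in place. C1 is controlled by the cyclopropane configuration from step 5, because the boat lets C10 reach only the face of the C1=C5 alkene that lies over the ring; C10 is controlled by the E geometry of the enol ether, which keeps the silyloxy group outside the boat and hence trans to the C1 methyl that must point inward. The step needs the boat (a cis-cyclopropane cannot reach the chair) and the E isomer only, since the Z enol ether would have to bring its oxygen inward beside the C1 methyl and should not react at this temperature. The inward C1 methyl makes this a hindered case that needs heat, but no hydrogen is placed for a competing homodienyl shift, and the ketal and silyl ether should be inert to neutral thermolysis.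

Step 11
Reactants: 19 (1S,10R)-10-(tert-butyldimethylsilyloxy)-4,4-(ethylenedioxy)-1,8-dimethylbicyclo[5.3.0]deca-5,8-diene
Product: 21 (1S,10R)-10-hydroxy-1,8-dimethylbicyclo[5.3.0]deca-5,8-dien-4-one, via hydroxy ketal 20 (not isolated)
Conditions: n-Bu4NF, THF, 0 °C → rt; then 1 M aq. HCl, rt, short
Reagents that add atoms: water, O
Why: Fluoride cleaves the silyl ether while C4 is still a ketal, so no enone with acidic C7 hydrogens meets basic fluoride, and brief dilute acid then hydrolyses the allylic ketal to the cross-conjugated dienone, both being standard deprotections.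

Step 12
Reactants: 21 (1S,10R)-10-hydroxy-1,8-dimethylbicyclo[5.3.0]deca-5,8-dien-4-one
Product: 22 (1S,8R,9S,10S)-8,9-epoxy-10-hydroxy-1,8-dimethylbicyclo[5.3.0]dec-5-en-4-one
Conditions: VO(acac)2 (5 mol%), t-BuOOH, CH2Cl2, 0 °C → rt
Reagents that add atoms: tert-butyl hydroperoxide, CC(C)(C)OO
Why: In this vanadium-catalysed hydroxyl-directed epoxidation the metal-bound C10 alkoxide delivers oxygen to C8=C9 on its own α face, as is usual for cyclohept-2-enols, while the electron-poor C5=C6 enone alkene should not react.

Step 13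
Reactants: 22 (1S,8R,9S,10S)-8,9-epoxy-10-hydroxy-1,8-dimethylbicyclo[5.3.0]dec-5-en-4-one
Product: 23 (1S,8R,9S,10S)-8,9-epoxy-1,8-dimethyl-10-(triethylsilyloxy)bicyclo[5.3.0]dec-5-en-4-one
Conditions: Et3SiCl, imidazole, DMF, 0 °C → rt
Reagents that add atoms: chlorotriethylsilane, CC[Si](CC)(CC)Cl
Why: Silylation of the secondary C10 alcohol leaves C6–OH as the only acylable hydroxyl in step 16, the triethylsilyl group being chosen to survive the organocerium and borane steps yet leave under buffered fluoride.

Step 14
Reactants: 23 (1S,8R,9S,10S)-8,9-epoxy-1,8-dimethyl-10-(triethylsilyloxy)bicyclo[5.3.0]dec-5-en-4-one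
Product: 24 (1S,4R,8R,9S,10S)-8,9-epoxy-1,8-dimethyl-4-(propan-2-yl)-10-(triethylsilyloxy)bicyclo[5.3.0]dec-5-en-4-ol
Conditions: CeCl3 (anhydrous), i-PrMgCl, THF, −78 °C
Reagents that add atoms: isopropylmagnesium chloride, CC(C)[Mg]Cl
Why: 1,2-Addition of the organocerium reagent suppresses enolisation, conjugate addition and β-hydride reduction, and the reagent should approach C4 from the α face, anti to the pseudo-axial C1 methyl that is 1,3 to the carbonyl, giving the β hydroxyl.

Step 15
Reactants: 24 (1S,4R,8R,9S,10S)-8,9-epoxy-1,8-dimethyl-4-(propan-2-yl)-10-(triethylsilyloxy)bicyclo[5.3.0]dec-5-en-4-ol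
Product: 26 (1S,4R,5S,6S,8R,9S,10S)-8,9-epoxy-1,8-dimethyl-4-(propan-2-yl)-10-(triethylsilyloxy)bicyclo[5.3.0]decane-4,6-diol, via alkylborane 25 (not isolated)
Conditions: BH3·THF, THF, 0 °C → rt; then 3 M aq. NaOH, 30% H2O2, 0 °C
Reagents that add atoms: hydrogen peroxide, OO
Why: In this hydroboration–oxidation boron goes to the less substituted C6 and hydrogen to C5 in a syn addition expected from the α face, anti to both the C1 methyl and the allylic C4–O bond, which sets H5 and O6 α (trans ring fusion) with retention on oxidation.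

Step 16
Reactants: 26 (1S,4R,5S,6S,8R,9S,10S)-8,9-epoxy-1,8-dimethyl-4-(propan-2-yl)-10-(triethylsilyloxy)bicyclo[5.3.0]decane-4,6-diol
Product: 27 10-O-triethylsilyl derivative of the target
Conditions: angelic acid, 2,4,6-Cl3C6H2COCl, Et3N, PhMe, rt; then 26, 80 °C
Reagents that add atoms: angelic acid, C/C=C(/C)C(=O)O
Why: Yamaguchi-type acylation with the mixed 2,4,6-trichlorobenzoic anhydride of angelic acid in hot toluene without a nucleophilic catalyst is known to keep the Z geometry of the angelate, and only the secondary C6 hydroxyl can react because the C4 hydroxyl is tertiary.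

Step 17
Reactants: 27 10-O-triethylsilyl derivative of the target
Product: 28 target
Conditions: HF·pyridine, pyridine, THF, 0 °C → rt
Reagents that add atoms: none
Why: Buffered fluoride desilylation should remove the triethylsilyl group without opening the epoxide or isomerising or cleaving the angelate.

**Compound list**

1 | 3-methylcyclopent-2-en-1-one | CC1=CC(=O)CC1 | starting material
2 | 2,3-dibromo-3-methylcyclopentan-1-one (racemic, not isolated) | CC1(Br)CCC(=O)C1Br | intermediate
3 | 2-bromo-3-methylcyclopent-2-en-1-one | CC1=C(Br)C(=O)CC1 | intermediate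
4 | 6-bromo-7-methyl-1,4-dioxaspiro[4.4]non-6-ene | CC1=C(Br)C2(CC1)OCCO2 | intermediate
5 | prop-2-yn-1-ol | C#CCO | starting material
6 | (Z)-3-(bromomagnesio)-2-methylprop-2-en-1-olate bromomagnesium salt (chelate, not isolated) | Br[Mg]/C=C(/C)CO[Mg]Br | intermediate
7 | (Z)-3-iodo-2-methylprop-2-en-1-ol | OC/C(C)=C\I | intermediate
8 | (7-methyl-1,4-dioxaspiro[4.4]non-6-en-6-yl)lithium (not isolated) | CC1=C([Li])C2(CC1)OCCO2 | intermediate
9 | lithium tri(propan-2-yloxy)(7-methyl-1,4-dioxaspiro[4.4]non-6-en-6-yl)borate (not isolated) | [Li+].CC1=C([B-](OC(C)C)(OC(C)C)OC(C)C)C2(CC1)OCCO2 | intermediate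
10 | (Z)-2-methyl-3-(7-methyl-1,4-dioxaspiro[4.4]non-6-en-6-yl)prop-2-en-1-ol | CC1=C(/C=C(/C)CO)C2(CC1)OCCO2 | intermediate
11 | [(1S,2R)-1-methyl-2-(7-methyl-1,4-dioxaspiro[4.4]non-6-en-6-yl)cyclopropyl]methanol | CC1=C([C@@H]3C[C@]3(C)CO)C2(CC1)OCCO2 | intermediate
12 | (1S,2R)-1-methyl-2-(7-methyl-1,4-dioxaspiro[4.4]non-6-en-6-yl)cyclopropane-1-carbaldehyde | CC1=C([C@@H]3C[C@]3(C)C=O)C2(CC1)OCCO2 | intermediate
13 | (methoxymethyl)triphenylphosphonium chloride | COC[P+](c1ccccc1)(c1ccccc1)c1ccccc1.[Cl-] | starting material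
14 | (methoxymethylidene)triphenylphosphorane (not isolated) | COC=P(c1ccccc1)(c1ccccc1)c1ccccc1 | intermediate
15 | 6-[(1R,2S)-2-(2-methoxyethenyl)-2-methylcyclopropyl]-7-methyl-1,4-dioxaspiro[4.4]non-6-ene (E/Z mixture) | CC1=C([C@@H]3C[C@]3(C)C=COC)C2(CC1)OCCO2 | intermediate
16 | 2-(acetoxymercurio)-2-[1-methyl-2-(7-methyl-1,4-dioxaspiro[4.4]non-6-en-6-yl)cyclopropyl]acetaldehyde (ring configured as in 15, epimers at the mercury-bearing carbon, not isolated) | CC1=C([C@@H]3C[C@]3(C)C([Hg]OC(C)=O)C=O)C2(CC1)OCCO2 | intermediate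
17 | 2-[(1R,2R)-1-methyl-2-(7-methyl-1,4-dioxaspiro[4.4]non-6-en-6-yl)cyclopropyl]acetaldehyde | CC1=C([C@@H]3C[C@]3(C)CC=O)C2(CC1)OCCO2 | intermediate
18 | tert-butyl({(E)-2-[(1S,2R)-1-methyl-2-(7-methyl-1,4-dioxaspiro[4.4]non-6-en-6-yl)cyclopropyl]ethenyl}oxy)dimethylsilane (Cope precursor; arms cis) | CC1=C([C@@H]3C[C@]3(C)/C=C/O[Si](C)(C)C(C)(C)C)C2(CC1)OCCO2 | intermediate
19 | (1S,10R)-10-(tert-butyldimethylsilyloxy)-4,4-(ethylenedioxy)-1,8-dimethylbicyclo[5.3.0]deca-5,8-diene (O10 α, C1 methyl β) | CC1=C[C@@H](O[Si](C)(C)C(C)(C)C)[C@@]2(C)CCC3(OCCO3)C2=CC1 | intermediate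
20 | (1S,10R)-4,4-(ethylenedioxy)-1,8-dimethylbicyclo[5.3.0]deca-5,8-dien-10-ol (not isolated) | CC1=C[C@@H](O)[C@@]2(C)CCC3(OCCO3)C2=CC1 | intermediate
21 | (1S,10R)-10-hydroxy-1,8-dimethylbicyclo[5.3.0]deca-5,8-dien-4-one | CC1=C[C@@H](O)[C@@]2(C)CCC(=O)C2=CC1 | intermediate
22 | (1S,8R,9S,10S)-8,9-epoxy-10-hydroxy-1,8-dimethylbicyclo[5.3.0]dec-5-en-4-one (epoxide α) | C1C[C@@]2(C)O[C@H]2[C@@H](O)[C@@]2(C)CCC(=O)C2=1 | intermediate
23 | (1S,8R,9S,10S)-8,9-epoxy-1,8-dimethyl-10-(triethylsilyloxy)bicyclo[5.3.0]dec-5-en-4-one | C1C[C@@]2(C)O[C@H]2[C@@H](O[Si](CC)(CC)CC)[C@@]2(C)CCC(=O)C2=1 | intermediate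
24 | (1S,4R,8R,9S,10S)-8,9-epoxy-1,8-dimethyl-4-(propan-2-yl)-10-(triethylsilyloxy)bicyclo[5.3.0]dec-5-en-4-ol (C4–OH β) | C1C[C@@]2(C)O[C@H]2[C@@H](O[Si](CC)(CC)CC)[C@@]2(C)CC[C@@](O)(C(C)C)C2=1 | intermediate
25 | C6 α-boryl, C4 O-boryl derivative of 24 with H5 α (not isolated) | B[C@H]1C[C@@]2(C)O[C@H]2[C@@H](O[Si](CC)(CC)CC)[C@@]2(C)CC[C@@](OB)(C(C)C)[C@H]12 | intermediate
26 | (1S,4R,5S,6S,8R,9S,10S)-8,9-epoxy-1,8-dimethyl-4-(propan-2-yl)-10-(triethylsilyloxy)bicyclo[5.3.0]decane-4,6-diol | O[C@H]1C[C@@]2(C)O[C@H]2[C@@H](O[Si](CC)(CC)CC)[C@@]2(C)CC[C@@](O)(C(C)C)[C@H]12 | intermediate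
27 | 6-angelate of 26 | C/C=C(/C)C(=O)O[C@H]1C[C@@]2(C)O[C@H]2[C@@H](O[Si](CC)(CC)CC)[C@@]2(C)CC[C@@](O)(C(C)C)[C@H]12 | intermediate
28 | target, (1S,4R,5S,6S,8R,9S,10S) in route numbering | C/C=C(/C)C(=O)O[C@H]1C[C@@]2(C)O[C@H]2[C@@H](O)[C@@]2(C)CC[C@@](O)(C(C)C)[C@H]12 | target

**Count and risks**

Total steps: 17. Longest linear sequence: 16 (steps 1, 2 and 4–17 from compound 1; step 3 is the side branch).

Steps most likely to fail:

Step 10. Bonding between the fully substituted C1 and C10, through a boat that holds the C1 methyl over the three-membered ring, may need temperatures at which the enol silane loses silicon, the allylic ketal eliminates and the cyclopropane epimerises to the unreactive trans isomer by reversible homolysis. The fallback carries boron instead of oxygen on the migrating arm. It sets out from aldehyde 12: a Takai–Utimoto olefination (CrCl2, LiI, Cl2CHB(pin), THF) should give the E-alkenylboronate F1, which has no hydrolysable enol ether and tolerates short heating at 150–170 °C in xylene. The same [3,3] shift should then give the allylic boronate F2 with boron α on C10. Oxidation with NaBO3·4H2O, with retention at carbon, returns to the hydroxy ketal 20, which re-enters at the acid stage of step 11.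

Step 15. Facial selectivity of borane addition may erode, because the α-isopropyl group on C4 crowds the face that the C1 methyl leaves open, and the C4 alkoxyborane may deliver hydride to the β face; reduction of the epoxide by excess borane is a second leak. The fallback sets H5 and O6 before the isopropyl group exists. It sets out from enone 23: copper-catalysed conjugate borylation (CuCl, NaOt-Bu, Xantphos, B2(pin)2, MeOH, THF) should add boron to C6 and, on protonation, hydrogen to C5, both anti to the C1 methyl, giving the β-boryl ketone F3. Oxidation with NaBO3·4H2O gives the β-hydroxy ketone F4. Addition of excess isopropylcerium reagent at −78 °C from the α face then returns to diol 26.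

Step 9. Enolisation may give a large share of the Z enol ether, and the silyl triflate may ionise the allylic ketal. The fallback makes the enol silane from a geometrically defined alkenyl metal instead of an enolate. It sets out from aldehyde 12: Takai iodo-olefination (CrCl2, CHI3, THF) should give the E-alkenyl iodide F5. Iodine–lithium exchange (t-BuLi, −78 °C) and oxidation of the alkenyllithium with bis(trimethylsilyl) peroxide should give the E-trimethylsilyl enol ether F6 with retention of geometry. Heating as in step 10 gives the trimethylsilyl ether F7, and fluoride as in step 11 returns to the hydroxy ketal 20.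

**Further compounds**

F1 | step 10 | 2-{(E)-2-[1-methyl-2-(7-methyl-1,4-dioxaspiro[4.4]non-6-en-6-yl)cyclopropyl]ethenyl}-4,4,5,5-tetramethyl-1,3,2-dioxaborolane (ring configured as in 12) | CC1=C([C@@H]3C[C@]3(C)/C=C/B4OC(C)(C)C(C)(C)O4)C2(CC1)OCCO2
F2 | step 10 | 10α-(pinacolatoboryl)-4,4-(ethylenedioxy)-1,8-dimethylbicyclo[5.3.0]deca-5,8-diene (C1 methyl β) | CC1=C[C@@H](B4OC(C)(C)C(C)(C)O4)[C@@]2(C)CCC3(OCCO3)C2=CC1
F3 | step 15 | 6α-(pinacolatoboryl)-5α-H derivative of ketone 23 (8,9-epoxy-1,8-dimethyl-10-(triethylsilyloxy)bicyclo[5.3.0]decan-4-one) | CC4(C)OB(OC4(C)C)[C@H]1C[C@@]2(C)O[C@H]2[C@@H](O[Si](CC)(CC)CC)[C@@]2(C)CCC(=O)[C@H]12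
F4 | step 15 | 8,9-epoxy-6α-hydroxy-1,8-dimethyl-10-(triethylsilyloxy)bicyclo[5.3.0]decan-4-one (H5 α) | O[C@H]1C[C@@]2(C)O[C@H]2[C@@H](O[Si](CC)(CC)CC)[C@@]2(C)CCC(=O)[C@H]12
F5 | step 9 | 6-{2-[(E)-2-iodoethenyl]-2-methylcyclopropyl}-7-methyl-1,4-dioxaspiro[4.4]non-6-ene (ring configured as in 12) | CC1=C([C@@H]3C[C@]3(C)/C=C/I)C2(CC1)OCCO2
F6 | step 9 | trimethyl({(E)-2-[1-methyl-2-(7-methyl-1,4-dioxaspiro[4.4]non-6-en-6-yl)cyclopropyl]ethenyl}oxy)silane (ring configured as in 18) | CC1=C([C@@H]3C[C@]3(C)/C=C/O[Si](C)(C)C)C2(CC1)OCCO2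
F7 | step 9 | (1S,10R)-4,4-(ethylenedioxy)-1,8-dimethyl-10-(trimethylsilyloxy)bicyclo[5.3.0]deca-5,8-diene | CC1=C[C@@H](O[Si](C)(C)C)[C@@]2(C)CCC3(OCCO3)C2=CC1
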